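The earlier runs and the new flask were generated by integration for substances that don't exist, and the scatter is random.

A closed flask keeps its monomer: every percent charged is still free, in chains, or gone some other way. So a run that comes to a standstill short of the full charge shows what a given amount of initiator has carried. You ask for a quick number, and your hunch is that the hottest flask, being fastest, gives the most. I reckon otherwise.

in all of them: free monomer 0.20 M

| charge | transfer agent | protic impurity | initiator | temperature | remark | time |
|---|---|---|---|---|---|---|
| cedar | 0.020 M | 4 mM | 2.7 mM | 12 °C | run made earlier |  |
| larch | 0.020 M | 4 mM | 6 mM | 29 °C | run made earlier |  |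
| Friday's | 0.0200 M | 4.00 mM | 4.0 mM | 20 °C |  | 5.0 min |
| Saturday's | 0.0200 M | 4.00 mM | 4.0 mM | 5 °C |  | 5.0 min |
| Monday's | 0.0200 M | 4.00 mM | 4.0 mM | 35 °C |  | 5.0 min |

- cedar (time / min: monomer in chains / %): 1.33: 14.9; 2.50: 26.6; 4.00: 36.7; 5.00: 39.6; 6.00: 44.6
- larch (time / min: monomer in chains / %): 0.833: 41.8; 1.50: 53.8; 2.50: 56.9; 3.00: 59.2; 4.00: 59.8

(readings scatter by 1 percentage point)

- the best flask by amount of monomer in chains, in percent of the free monomer charged; "all alike" if 1.5 percentage points covers them all (Friday's / Saturday's / Monday's / all alike)
- amount of monomer in chains at the end, in percent of the free monomer charged, Friday's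
- amount of monomer in chains at the end, in percent of the free monomer charged, Saturday's
- amount of monomer in chains at the end, in percent of the free monomer charged, Monday's

- a reading or a percentage of monomer in chains counts all its forms, free or not

The larch run has stopped: it reads 59.2 % and then 59.8 %, within the scatter of 1 percentage point. Dividing that last reading, as an amount, by the initiator charged gives 19.9 of monomer in chains per initiator, which I call the chain yield, a cousin of the kinetic chain length. The cedar run, colder, reads 33.0 on the same count, more than larch, and is still rising. But the two runs differ in initiator as well as in temperature, so this pair does not separate the two settings.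

Monday's is hotter than larch. I carry the larch yield over unchanged, as a rough assumption, and multiply by Monday's initiator, which gives 39.9 % of the charge. Friday's stands between the two runs in temperature and in initiator, so as a rough guess I put its yield between theirs, which gives 39.9 % to 66.1 % of the charge. I therefore expect Monday's to fall behind Friday's.

The forecast, reckoned by another road than mine, names Friday's: 61 % (54 % to 68 %) for Friday's, 34 % (27 % to 41 %) for Saturday's, 39 % (29 % to 50 %) for Monday's, with “The middle temperature wins”.

The flasks give 55.3 % for Friday's, the best, then 44.1 % for Saturday's and 41.6 % for Monday's. The forecast's choice stands, and its Monday's value is within its range, but Friday's lies 5.7 points below it and Saturday's 10 points above it.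

    free monomer + initiator → living end + monomer in chains (k = 42.0 L mol⁻¹ min⁻¹, Ea = 57.0 kJ mol⁻¹)
    free monomer + living end → monomer in chains + living end, rate k2*[living end]*[free monomer] (k = 98.0 L mol⁻¹ min⁻¹, Ea = 42.0 kJ mol⁻¹)
    living end + transfer agent → dead chain (kL = 14.0 L mol⁻¹ min⁻¹, Ea = 62.0 kJ mol⁻¹)
    crystals ⇌ monomer in chains, rate k4*(cs4 - [monomer in chains]) while solid is left; crystals form when [monomer in chains] > cs4 (solubility = 29.0 mM, k = 3.10 min⁻¹)
    protic impurity + free monomer → quenched substrate (k = 11.0 L mol⁻¹ min⁻¹, Ea = 48.0 kJ mol⁻¹)
    free monomer → uncatalysed product (k = 0.110 min⁻¹, Ea = 87.0 kJ mol⁻¹)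
    (constants at 20 °C)

Monday's ends with a chain yield of 20.8, and waiting changes nothing: it stands at 41.7 % after 50.0 min. Saturday's is a different case: left until 50.0 min it reaches 78.7 % instead of 44.1 %, and with the initiator level held it reaches 88.9 %, so the reading at that time and the falling level of initiator are two parts of why Saturday's ends where it does.

The neighbour of Monday's charged with 0.0010 M of initiator gets 9.97 % from the chain yield. The computed result for that flask is 13.1 %.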